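A small charge of free catalyst, 1.5 mM beside 1.5 M of substrate, turns substrate into open intermediate and back. A second small charge, of second catalyst, joins open intermediate and partner into target, while capture agent takes open intermediate aside.

    substrate + free catalyst ⇌ free catalyst + open intermediate (K1 = 0.12, k1 = 59 /M/s)
    open intermediate + capture agent → trapped intermediate (k2 = 0.012 /M/s)
    partner + second catalyst + open intermediate → second catalyst + target (k3 = 3.2 /M²/s)

the same everywhere: substrate 1.5 M; partner 2.25 M; capture agent 0.450 M; free catalyst 1.5 mM; time 30 s
- Thursday's: second catalyst 0.80 mM
- Tuesday's: second catalyst 1.5 mM
- Wednesday's: second catalyst 3.0 mM

- "hardly changes" means that all values lie within two and a half points (for a concentration: within two and a half percent of the largest)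
- run time (Thursday's): 30 s

- amount of target at the end, in percent of the substrate charged for Thursday's, Tuesday's, Wednesday's, in this order
- how that number moves from the first to the last of them (rises, then falls / falls, then rises / rises all the way / hardly changes / falls all the way)

I take the first step as standing at balance (a pre-equilibrium) and reckon with what it leaves free. Open intermediate over substrate then stands at 0.12, so the balance share, the part of substrate and open intermediate together that is present as open intermediate, is 10.7%. With 1.5 M charged, that is a pool of 0.161 M.

Two times matter. The settling time, forward and back steps taken together over the free catalyst, is 1.21 s. The drain time of open intermediate by the step to target alone, the reciprocal of 3.2 /M²/s times partner and second catalyst as charged, is 174 s in Thursday's flask. The settling time is far shorter than the drain time, by a ratio of 144, so I hold the pool at full height after the settling time and let target grow steadily from it.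

The yield is then the balance share times the time left, divided by the drain time. That gives 1.77% for Thursday's flask, 3.33% for Tuesday's and 6.66% for Wednesday's, rising with the second catalyst.

The forecast gives 1.7%, 3.2% and 6.1%, which ends lower than my 6.66%, and it calls the shape rises all the way. Its grounds: “The yield therefore rises almost linearly, only slightly below proportional”.

The simulation gives 1.72%, 3.16% and 6.10%, and the shape is rises all the way.

In Thursday's flask the first step reaches the midpoint of its turnover up to the end at 1.21 s, and the step to target reaches its own much later, at 15.4 s of a run of 30 s. At 30.0 s Thursday's flask holds 86.5% of the substrate charged as substrate and 10.2% as open intermediate, and the balance share of those two together comes to 10.3%. Wednesday's flask at 30.0 s holds 82.8% as substrate; the balance share of that plus the open intermediate comes to 9.89%, and open intermediate stands at 9.63%.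

The numbers of this flask are assumed; the result is computed.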